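**Retrosynthetic overview**
- Target 10 comes from its N-mesyl derivative 9 by N–S cleavage.
- 9 comes from the ethynyl sulfonanilide 7. The route rests on the C2–H/C3–Br pattern of the pyrrole ring: it is what results from adding N1 and a bromine across a terminal alkyne bound through C3 to C3a, so one step forms N1–C2 and C3–Br.
- 7 comes from 4,5-dibromo-2-ethynylaniline 5 and MsCl. The C3a–C3 bond of 5 is made by Sonogashira coupling of iodide 2 with ethynyltrimethylsilane 3, and 2 by ortho-iodination of 3,4-dibromoaniline 1.
- Ring order: the benzo ring is bought with the C5 and C6 bromines in place; the pyrrole ring is the only ring formed, in step 5.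

Key step: step 5

Remark: 1, 3 and 6 are taken as commercial materials. The target has no stereocentre, so no stereocontrol is needed.

**Step 1**
Reactants: 1 3,4-dibromoaniline
Product: 2 4,5-dibromo-2-iodoaniline
Conditions: NIS (1.05 equiv), MeCN, 0 °C to rt, dark
Reagents that add atoms: N-iodosuccinimide, O=C1CCC(=O)N1I
Why: Electrophilic aromatic iodination ortho to the amino group (para is blocked by bromine), which should occur at C6 because it is unhindered and para to the C3 bromine, whereas C2 is wedged between NH2 and Br.

**Step 2**
Reactants: 2 4,5-dibromo-2-iodoaniline; 3 ethynyltrimethylsilane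
Product: 4 4,5-dibromo-2-[(trimethylsilyl)ethynyl]aniline
Conditions: PdCl2(PPh3)2 (2 mol%), CuI (4 mol%), Et3N/THF, rt, N2
Reagents that add atoms: none
Why: Sonogashira coupling in which zerovalent palladium inserts into C–I far faster than into C–Br at room temperature, so only the iodide should be alkynylated, while the silyl cap blocks a second coupling and homocoupling of the product.

**Step 3**
Reactants: 4 4,5-dibromo-2-[(trimethylsilyl)ethynyl]aniline
Product: 5 4,5-dibromo-2-ethynylaniline
Conditions: K2CO3 (0.2 equiv), MeOH/THF, rt
Reagents that add atoms: none
Why: Base-catalysed methanolysis of the alkynyl C–Si bond (protodesilylation), which should leave the aryl bromides and the free amine untouched.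

**Step 4**
Reactants: 5 4,5-dibromo-2-ethynylaniline; 6 methanesulfonyl chloride
Product: 7 N-(4,5-dibromo-2-ethynylphenyl)methanesulfonamide
Conditions: MsCl (1.1 equiv), pyridine, CH2Cl2, 0 °C to rt
Reagents that add atoms: none
Why: N-sulfonylation of a primary aniline, where pyridine as a weak base should stop the reaction at the monosulfonamide because it does not deprotonate the product enough for a second sulfonylation.

**Step 5**
Reactants: 7 N-(4,5-dibromo-2-ethynylphenyl)methanesulfonamide
Product: 9 3,5,6-tribromo-1-(methylsulfonyl)-1H-indole, via indol-3-ylcopper bromide 8 (not isolated)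
Conditions: CuBr2 (3 equiv), DMSO, rt to 40 °C, N2
Reagents that add atoms: CuBr2, Br[Cu]Br
Why: CuBr2 π-activates the ethynyl group of 7 and the sulfonamide nitrogen adds anti to the terminal carbon, releasing HBr and giving the divalent-copper indol-3-yl species 8; a second CuBr2 oxidises 8 to a trivalent-copper aryl bromide, which reductively eliminates the C3–Br bond and leaves two CuBr. The closest known reaction type is the CuX2-mediated cyclisation–halogenation of N-sulfonyl and N-acyl 2-alkynylanilines to 3-haloindoles, applied here to a terminal alkyne, the least explored case of that class. The pyrrole ring closes in a 5-endo-dig mode through the N1–C2 bond, and no stereocentre is formed. If 8 is protonated by the liberated HBr, the resulting 3-unsubstituted N-mesylindole should be brominated at C3 by CuBr2, so both branches converge on 9. Cyclisation must outrun dibromination and oxidative dimerisation of the alkyne, which the ortho-placed acidic N–H, the base-free medium and the inert atmosphere should secure; bromination must stop at C3, which the N-mesyl group and the two ring bromines should secure by deactivating C2 and the benzo ring.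

**Step 6**
Reactants: 9 3,5,6-tribromo-1-(methylsulfonyl)-1H-indole
Product: 10 3,5,6-tribromo-1H-indole
Conditions: 2 M aq NaOH (3 equiv), 1,4-dioxane, 50 °C; then aq NH4Cl
Reagents that add atoms: none
Why: Nucleophilic N-desulfonylation in which the electron-poor tribromoindolide is a good leaving group, run with hydroxide in a methanol-free medium so the mesyl group leaves as methanesulfonate and not as an alkylating methyl ester, and quenched with NH4Cl to spare the acid-sensitive 3-bromoindole.

**Compound list**
1 | 3,4-dibromoaniline | Nc1ccc(Br)c(Br)c1 | starting material
2 | 4,5-dibromo-2-iodoaniline | Nc1cc(Br)c(Br)cc1I | intermediate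
3 | ethynyltrimethylsilane | C#C[Si](C)(C)C | starting material
4 | 4,5-dibromo-2-[(trimethylsilyl)ethynyl]aniline | C[Si](C)(C)C#Cc1cc(Br)c(Br)cc1N | intermediate
5 | 4,5-dibromo-2-ethynylaniline | C#Cc1cc(Br)c(Br)cc1N | intermediate
6 | methanesulfonyl chloride | CS(=O)(=O)Cl | starting material
7 | N-(4,5-dibromo-2-ethynylphenyl)methanesulfonamide | CS(=O)(=O)Nc1cc(Br)c(Br)cc1C#C | intermediate
8 | [5,6-dibromo-1-(methylsulfonyl)-1H-indol-3-yl]copper bromide (not isolated) | CS(=O)(=O)n1cc([Cu]Br)c2cc(Br)c(Br)cc21 | intermediate
9 | 3,5,6-tribromo-1-(methylsulfonyl)-1H-indole | CS(=O)(=O)n1cc(Br)c2cc(Br)c(Br)cc21 | intermediate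
10 | 3,5,6-tribromo-1H-indole | Brc1cc2[nH]cc(Br)c2cc1Br | target

**Total step count:** 6
**Longest linear sequence:** 6 steps (1 → 2 → 4 → 5 → 7 → 9 → 10)

**Steps most likely to fail**

1. Step 5. The terminal alkyne may be consumed by bromine addition across the triple bond or by oxidative dimerisation before nitrogen closes the ring, or protonation of the organocopper may not be followed by complete bromination at C3. The fallback separates ring closure from halogenation. It sets out from 7, which should cyclise with catalytic Cu(OAc)2 in 1,2-dichloroethane at reflux (5-endo-dig hydroamination of a 2-ethynyl sulfonanilide) to 5,6-dibromo-1-(methylsulfonyl)-1H-indole F1. Electrophilic bromination of this at C3 with Br2 in CH2Cl2 at 0 °C to rt should then give 9, where the route is rejoined.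

2. Step 4. Sulfonylation of the weakly nucleophilic, bromine-deactivated aniline may stall, or it may run on partly to the imide and give a mixture. The fallback drives the reaction to one defined product and then trims it. It sets out from 5, which with excess MsCl and Et3N in CH2Cl2 should be sulfonylated exhaustively to N-(4,5-dibromo-2-ethynylphenyl)-N-(methylsulfonyl)methanesulfonamide F2. One mesyl group is then cleaved with 1 M aq NaOH in THF at rt, the sulfonamide anion formed being inert to further attack, and acidification gives 7, where the route is rejoined.

3. Step 6. The C3 bromine may be lost, or the free 3-bromoindole may decompose during basic cleavage or work-up. The fallback avoids N-protection. It sets out from 5, which should cyclise as the free 2-ethynylaniline with CuI in DMF at 100 °C to 5,6-dibromo-1H-indole F3. Bromination of this with NBS in DMF at 0 °C at C3, the most nucleophilic position of the free indole, should give the target 10 directly from a neutral medium.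

**Further compounds**
F1 | step 5 | 5,6-dibromo-1-(methylsulfonyl)-1H-indole | CS(=O)(=O)n1ccc2cc(Br)c(Br)cc21
F2 | step 4 | N-(4,5-dibromo-2-ethynylphenyl)-N-(methylsulfonyl)methanesulfonamide | CS(=O)(=O)N(c1cc(Br)c(Br)cc1C#C)S(C)(=O)=O
F3 | step 6 | 5,6-dibromo-1H-indole | Brc1cc2cc[nH]c2cc1Br
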